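Ring positions of the target follow flavanone numbering (O1, C2, C3, C4, C4a, C5–C8, C8a). C3 and C5 of the acetophenone intermediates become C8 and C6 of the target.

## Analysis of the target

The target, (2R,3R)-3,5,7-trihydroxy-2-(4-hydroxyphenyl)-6,8-bis(3-methylbut-2-enyl)chroman-4-one (C25H28O6), is a dihydroflavonol. It is a benzo-fused dihydropyranone (rings A and C) with a 4-hydroxyphenyl group (ring B) on C2 and a secondary hydroxyl on C3. Ring A is hexasubstituted: O1 (on C8a), the 7-OH and the 5-OH alternate with three carbon substituents, namely the acyl carbon C4 on C4a and one prenyl group each on C6 and C8. The only stereocentres are C2 and C3, both R, which places the aryl group and the hydroxyl trans on ring C. This is the more stable relative arrangement, so the real issue is absolute configuration. The sensitive elements are: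
- the two trisubstituted prenyl alkenes, which are attacked by electrophilic oxidants, lost on hydrogenation, and closed by acid onto a neighbouring phenol to give dimethylchromans;
- the α-hydroxy ketone at C3/C4, which can epimerise or be oxidised to the flavonol under base;
- the benzylic O1–C2 ether para to a phenol, which can open reversibly.

The difficulty is twofold. Two C-prenyl groups must be placed on defined carbons of an electron-rich, ambident trioxygenated ring without O-alkylation, over-alkylation or dearomatisation. The oxidation that creates C2 and C3 must also select the conjugated alkene over two more electron-rich ones, and do so enantioselectively.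

The strategy rests on one structural feature. Once ring C is opened at O1–C2, ring A is a mirror-symmetric 2,4,6-trioxygenated acetophenone. In it, C6 and C8 are each ortho to one of the two oxygens beside the acyl-bearing carbon (O5 on C5, O1 on C8a), and the other ortho neighbour of both oxygens is the substituted carbon C4a. Each of these oxygens can therefore pass an allyl unit to exactly one open ring carbon.

## Retrosynthetic reasoning

**18 ⇒ 16.** The O1–C2 bond of ring C is cut first, together with the four O-protecting groups, leading back to the tetra-MOM epoxy ketone 16 (through its unmasked form 17). This is the one bond of ring C that forms with simple stereochemical bookkeeping. The phenolic oxygen displaces the epoxide oxygen at the benzylic carbon with inversion and the C3–O bond is never broken, so a trans epoxide of defined configuration becomes the 2,3-trans product. Cutting C2–C3 or C3–C4 instead would require an asymmetric aldol or acylation on a hexasubstituted arene. Ring A of 16 carries two identical ortho oxygens, so no differentiation is needed. The forward step must unmask the phenols and close the ring without letting acid act on the prenyl groups.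

**16 ⇒ 15.** Removing the epoxide oxygen gives the (E)-enone 15. Both stereocentres are thereby reduced to one face-selective oxygen transfer to a planar alkene. A nucleophilic oxidant is required, because 15 contains two trisubstituted, electron-rich alkenes that an electrophilic epoxidation or dihydroxylation would attack first. A hydroperoxide anion adds only to the electron-poor enone. Catalyst control by a homochiral polypeptide has to set Cα as R and Cβ as S.

**15 ⇒ 11 + 13.** The Cα=Cβ double bond is cut by a retro-aldol condensation into methyl ketone 11 and aldehyde 13, which comes from 12 by protection. This is the most convergent cut: ring B and C2 arrive in one piece, and all chemistry on the crowded ring A is finished before any stereocentre exists. Every phenol must be etherified at this stage, since a free ortho hydroxyl would add to the enone in a ring-closing conjugate addition or divert the later peroxide step.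

**11 ⇒ 10.** Two O–MOM bonds are removed to reveal diphenol 10. Nothing skeletal is gained. The step exists because 10, the direct product of the rearrangement, has its two hydroxyls free.

**10 ⇒ 6.** The two aryl–CH2 bonds (at C6 and C8 of the target) are cut in a double retro-[3,3] shift that returns each five-carbon unit to the adjacent oxygen as a 1,1-dimethylallyl ether, giving bis-ether 6. This avoids forming the C–C bonds intermolecularly on an ambident 1,3,5-trioxygenated ring, with its O- versus C-attack and mono-, di- and geminal mixtures. In 6 each ether oxygen has exactly one unsubstituted ortho carbon, so the substrate dictates where the bond forms, and allylic transposition converts the tertiary ether into the linear prenyl group. Two skeletal bonds are gained in one reagent-free operation. The forward step needs two successive ortho shifts, without loss of the tertiary allyl groups and without ring closure of the new ortho-prenylphenols.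

**6 ⇒ 2 + 4.** The two tertiary alkyl C–O bonds are cut, giving diphenol 2 and two equivalents of carbonate 4, itself derived from alcohol 3. A tertiary allylic aryl ether cannot be made by direct displacement. Ionisation of 4 by a zerovalent palladium catalyst to a π-allyl intermediate, followed by phenoxide attack at the more substituted terminus, is the established solution. Forward, both hydrogen-bonded hydroxyls have to react and the kinetic branched ethers must not isomerise.

**2 ⇒ 1.** Finally the 4-O–MOM bond is cut to give the commercial ketone 1. Its acetyl group is the later aldol donor and, in the rearrangement, the blocking group on C4a. The protection has to single out the 4-hydroxyl, which is the most acidic and the only one not tied to the carbonyl.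

## Alternatives that were turned down

**Alternative 1:** 
- Disconnection: ring C is cut at O1–C2 and C3–C4, a retro-[4+2] into a four-atom heterodiene (O1, C8a, C4a, C4) and a two-carbon dienophile (C2, C3).
- Forward key step: the diprenylated salicylaldehyde A2 is condensed with an orthoformate under acid to give the 4-methoxy ortho-quinone methide A3 in situ. A3 adds across the (E)-enol acetate A4 to give the 4-methoxyflavan-3-yl acetate A1.
- In favour: it is the most convergent plan considered. Ring C and three contiguous sp3 carbons form in one step, the E geometry of A4 is transferred suprafacially into the 2,3-trans relationship, and rearomatisation of ring A drives the addition.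
- Against, for this target:
  - Nothing controls absolute configuration. A1 would be racemic unless a chiral acid catalyst tolerating this hexasubstituted heterodiene were developed.
  - A1 is at the wrong oxidation level at C4. The methyl ether must be hydrolysed, the benzylic alcohol oxidised next to an electron-rich ring and two prenyl alkenes, and the acetate removed without epimerising C3.
  - A4 carries a donor at each alkene carbon, so flavan- versus isoflavan-type orientation depends on the aryl group outweighing the acetoxy group.
  - A2 has a free phenol beside a prenyl group under acid, which invites chroman formation. A2 must itself be made, most plausibly by the same Claisen chemistry as here, so the ring A problem is not avoided.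
- Comparison: Alternative 1 is stronger on convergence and on bonds formed in the key step. The chosen route takes two steps to form ring C, but sets both stereocentres by catalyst control at the correct oxidation level and ends with a deprotection instead of redox adjustments.

**Alternative 2:** 
- Disconnection: three bonds of ring A (C6–C7, C7–C8, C4a–C8a) are cut, so ring A is assembled from non-aromatic pieces.
- Forward key step: heating the 3-siloxy-4-prenylcyclobutenone A6 with the prenylated siloxyalkyne A7 triggers electrocyclic ring opening, ketene–alkyne [2+2] addition, a second ring opening, 6π closure and tautomerisation to the symmetric phenol A5.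
- In favour: regiochemistry follows from the connectivity of A6 and A7, so O- versus C-alkylation never arises. The prenyl groups are introduced on non-aromatic precursors, and the three oxygens of A5 are differentiated.
- Against, for this target:
  - Ring A is a symmetrical trioxygenated ring that can be bought with the acyl carbon attached (1). Building it from A6 and A7 costs several steps for each fragment, and both are sensitive.
  - A5 still lacks C4, which would have to be introduced between two bulky silyloxy groups.
  - Ring C and the stereocentres are not addressed at all.
- Comparison: Alternative 2 is stronger on regiochemical certainty and avoids the thermal hazards of allyl aryl ethers. In the chosen route the symmetry of 6 and its blocked carbon should give the same outcome in one step, two operations away from 1, with the acetyl group present from the start.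

**Alternative 3:** 
- Disconnection: ring A is cut at C8–C8a and C4a–C5 and made last, by a formal [3+3] cyclocondensation on a preformed enantiopure ring C.
- Forward key step: the bis-silyl dienol ether A9 adds through its terminal carbon to C6 of the 5-bromodihydropyranone A10. The resulting enolate attacks the ester carbon, and a double elimination (ester alkoxy group and bromide) aromatises ring A to give A8, two MOM groups short of the target.
- In favour: C2 and C3 are set early on a small ring, the prenyl groups come from enolate alkylations, ring A regiochemistry is fixed by connectivity, and the end game is one deprotection.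
- Against, for this target:
  - A10 has to be made as the single (2R,3R) isomer over several steps.
  - Its C2–O1 bond belongs to a vinylogous ester and is benzylic to an oxygenated ring, so Lewis acid can open it and scramble C2. C3 is epimerisable α to the ketone.
  - Both reacting carbons of A9 carry a prenyl group, so two fully substituted aromatic carbons must form from hindered termini, with α- versus γ-attack in competition.
  - An annulation with this substitution pattern has no close analogy and would have to be developed.
- Comparison: Alternative 3 is stronger on late-stage convergence and shields the stereocentres from ring A chemistry. The chosen route uses only reaction types established for their substrate classes and creates the stereocentres two steps from the end, after all forcing conditions.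

Key step: step 4

Assumption: poly-L-leucine is taken to transfer oxygen to enone 15 with the facial sense established for simple (E)-chalcones, giving the (αR,βS)-epoxide; if the substitution pattern reversed that sense, poly-D-leucine would be used in the same way.

## Route

Step 1
Reactants: 1 2,4,6-trihydroxyacetophenone
Product: 2 1-[2,6-dihydroxy-4-(methoxymethoxy)phenyl]ethanone
Conditions: MOMCl (1.05 equiv), i-Pr2NEt, CH2Cl2/THF, 0 °C
Reagents that add atoms: chloromethyl methyl ether (MOMCl), COCCl
Why: The 4-hydroxyl is para to the acetyl group, the most acidic, and the only one not hydrogen-bonded to the carbonyl, so one equivalent of the chloromethyl ether should alkylate it first (Williamson-type O-alkylation, acetal protection). The two ortho hydroxyls stay free and equivalent.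

Step 2
Reactants: 3 2-methylbut-3-en-2-ol
Product: 4 tert-butyl 2-methylbut-3-en-2-yl carbonate
Conditions: n-BuLi, THF, −78 → 0 °C; then Boc2O, 0 °C → rt
Reagents that add atoms: di-tert-butyl dicarbonate (Boc2O), CC(C)(C)OC(=O)OC(=O)OC(C)(C)C
Why: Deprotonation of the tertiary alcohol and alkoxycarbonylation of the alkoxide with the dicarbonate gives the mixed carbonate. The tertiary allylic C–O bond does not ionise under these basic conditions.

Step 3
Reactants: 2 1-[2,6-dihydroxy-4-(methoxymethoxy)phenyl]ethanone; 4 tert-butyl 2-methylbut-3-en-2-yl carbonate
Product: 6 1-[4-(methoxymethoxy)-2,6-bis(2-methylbut-3-en-2-yloxy)phenyl]ethanone, via mono(1,1-dimethylallyl) ether 5 (not isolated)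
Conditions: 4 (3 equiv), Pd(PPh3)4 (5 mol%), THF, 0 °C
Reagents that add atoms: none
Why: Tsuji–Trost-type decarboxylative allylic etherification: zerovalent palladium ionises the tertiary carbonate, and the tert-butoxide released on loss of CO2 deprotonates the phenol. The phenoxide attacks the more substituted terminus of the π-(1,1-dimethylallyl)palladium cation under kinetic control at low temperature, giving the tertiary ether and not the linear prenyl ether. The two ortho hydroxyls react in turn, through mono-ether 5.

Step 4
Reactants: 6 1-[4-(methoxymethoxy)-2,6-bis(2-methylbut-3-en-2-yloxy)phenyl]ethanone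
Product: 10 1-[2,6-dihydroxy-4-(methoxymethoxy)-3,5-bis(3-methylbut-2-enyl)phenyl]ethanone, via first cyclohexadienone 7 (not isolated), via mono-rearranged phenol ether 8 (not isolated), via second cyclohexadienone 9 (not isolated)
Conditions: PhNEt2 (degassed), 120 °C, Ar
Reagents that add atoms: none
Why: Each aryl 1,1-dimethylallyl ether undergoes a concerted suprafacial [3,3]-sigmatropic shift (aromatic Claisen rearrangement) through a chair-like six-membered transition state in which the terminal vinyl CH2 bonds to the one unsubstituted ortho carbon as the tertiary C–O bond breaks; dienone 7 enolises to phenol 8, and the second ether repeats the sequence through dienone 9 to 10. The closest known reaction type is the thermal ortho-Claisen rearrangement of aryl 1,1-dimethylallyl ethers to ortho-prenylphenols. No ring is closed and no stereocentre is set; the sp3 ring carbons of 7 and 9 disappear on tautomerisation. The selectivity needed is ortho migration with allylic transposition at both sites, so that linear 3-methylbut-2-enyl groups and not 1,1-dimethylallyl groups end up on the ring. The substrate secures the site because the second ortho carbon of each oxygen bears the acetyl group: a shift to it gives a dienone that cannot enolise and reverts, and onward migration from there to the para carbon would require the hindered CMe2 terminus to bond to the ring. The weak tertiary C–O bond and the crowding of two bulky ethers around the acetyl group lower the barrier, so about 120 °C should suffice, below the range where an ortho-prenylphenol closes onto its own double bond. The weakly basic amine solvent speeds enolisation of the dienones and buffers adventitious acid, and each new phenol is held in a hydrogen bond to the acetyl oxygen. The aryl MOM ether and the ketone are inert under these neutral thermal conditions.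

Step 5
Reactants: 10 1-[2,6-dihydroxy-4-(methoxymethoxy)-3,5-bis(3-methylbut-2-enyl)phenyl]ethanone
Product: 11 1-[2,4,6-tris(methoxymethoxy)-3,5-bis(3-methylbut-2-enyl)phenyl]ethanone
Conditions: NaH (2.3 equiv), MOMCl, DMF, 0 °C → rt
Reagents that add atoms: chloromethyl methyl ether (MOMCl), COCCl
Why: Both phenols are flanked by the acetyl and a prenyl group and take part in hydrogen bonding to the carbonyl, so they are deprotonated irreversibly with NaH and the phenoxides O-alkylated in DMF (Williamson-type MOM protection). Masking both prevents conjugate ring closure and phenoxide-directed side oxidation in the next two steps.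

Step 6
Reactants: 12 4-hydroxybenzaldehyde
Product: 13 4-(methoxymethoxy)benzaldehyde
Conditions: MOMCl, i-Pr2NEt, CH2Cl2, 0 °C → rt
Reagents that add atoms: chloromethyl methyl ether (MOMCl), COCCl
Why: Standard MOM protection of a phenol. It keeps the aldehyde from being deactivated as its phenoxide in the aldol step and lets ring B be unmasked together with ring A at the end.

Step 7
Reactants: 11 1-[2,4,6-tris(methoxymethoxy)-3,5-bis(3-methylbut-2-enyl)phenyl]ethanone; 13 4-(methoxymethoxy)benzaldehyde
Product: 15 (E)-3-[4-(methoxymethoxy)phenyl]-1-[2,4,6-tris(methoxymethoxy)-3,5-bis(3-methylbut-2-enyl)phenyl]prop-2-en-1-one, via β-hydroxy ketone aldol adduct 14 (not isolated)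
Conditions: KOH, EtOH/H2O, rt
Reagents that add atoms: none
Why: Claisen–Schmidt condensation: the methyl ketone enolate adds to the non-enolisable aldehyde and aldol 14 loses water by E1cB to the conjugated enone, the E geometry being thermodynamically preferred. Fully etherified 2,6-dioxygenated acetophenones are competent partners because the reacting methyl group lies outside the congested ring plane.

Step 8
Reactants: 15 (E)-3-[4-(methoxymethoxy)phenyl]-1-[2,4,6-tris(methoxymethoxy)-3,5-bis(3-methylbut-2-enyl)phenyl]prop-2-en-1-one
Product: 16 [(2R,3S)-3-[4-(methoxymethoxy)phenyl]oxiran-2-yl][2,4,6-tris(methoxymethoxy)-3,5-bis(3-methylbut-2-enyl)phenyl]methanone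
Conditions: poly-L-leucine, urea·H2O2, DBU, THF, rt
Reagents that add atoms: urea–hydrogen peroxide adduct, NC(N)=O.OO
Why: Juliá–Colonna epoxidation, an asymmetric Weitz–Scheffer reaction: hydroperoxide anion adds to Cβ of the enone held by the N-terminal NH groups of the helical poly-L-leucine, and the enolate closes on oxygen with loss of hydroxide. This should set Cα as R and Cβ as S in the trans epoxide. The nucleophilic oxidant leaves the electron-rich prenyl alkenes untouched.

Step 9
Reactants: 16 [(2R,3S)-3-[4-(methoxymethoxy)phenyl]oxiran-2-yl][2,4,6-tris(methoxymethoxy)-3,5-bis(3-methylbut-2-enyl)phenyl]methanone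
Product: 18 (2R,3R)-3,5,7-trihydroxy-2-(4-hydroxyphenyl)-6,8-bis(3-methylbut-2-enyl)-2,3-dihydrochromen-4-one (6,8-diprenylaromadendrin), via tetraphenolic epoxy ketone 17 (not isolated)
Conditions: HCl (1.25 M in MeOH), THF, 40 °C, short reaction time
Reagents that add atoms: none
Why: Acid-mediated acetal cleavage and intramolecular epoxide opening, the known epoxy-chalcone to dihydroflavonol cyclisation: either of the two equivalent ortho phenols attacks the protonated epoxide at the benzylic carbon in a 6-endo closure with inversion (S at Cβ becomes R at C2), while the C3–O bond of the epoxide is untouched (R retained). The benzylic carbon is activated by the para-oxygenated ring B, attack at the carbon α to the carbonyl is disfavoured, and the 2,3-trans product is also the thermodynamically preferred one.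

## Compound list

1 | 2,4,6-trihydroxyacetophenone | CC(=O)c1c(O)cc(O)cc1O | starting material
2 | 1-[2,6-dihydroxy-4-(methoxymethoxy)phenyl]ethanone | CC(=O)c1c(O)cc(OCOC)cc1O | intermediate
3 | 2-methylbut-3-en-2-ol | C=CC(C)(C)O | starting material
4 | tert-butyl 2-methylbut-3-en-2-yl carbonate | C=CC(C)(C)OC(=O)OC(C)(C)C | intermediate
5 | 1-[2-hydroxy-4-(methoxymethoxy)-6-(2-methylbut-3-en-2-yloxy)phenyl]ethanone | CC(=O)c1c(O)cc(OCOC)cc1OC(C)(C)C=C | intermediate
6 | 1-[4-(methoxymethoxy)-2,6-bis(2-methylbut-3-en-2-yloxy)phenyl]ethanone | CC(=O)c1c(OC(C)(C)C=C)cc(OCOC)cc1OC(C)(C)C=C | intermediate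
7 | 2-acetyl-5-(methoxymethoxy)-3-(2-methylbut-3-en-2-yloxy)-6-(3-methylbut-2-enyl)cyclohexa-2,4-dien-1-one (racemic) | CC(=O)C1=C(OC(C)(C)C=C)C=C(OCOC)C(CC=C(C)C)C1=O | intermediate
8 | 1-[2-hydroxy-4-(methoxymethoxy)-3-(3-methylbut-2-enyl)-6-(2-methylbut-3-en-2-yloxy)phenyl]ethanone | CC(=O)c1c(O)c(CC=C(C)C)c(OCOC)cc1OC(C)(C)C=C | intermediate
9 | 2-acetyl-3-hydroxy-5-(methoxymethoxy)-4,6-bis(3-methylbut-2-enyl)cyclohexa-2,4-dien-1-one (racemic) | CC(=O)C1=C(O)C(CC=C(C)C)=C(OCOC)C(CC=C(C)C)C1=O | intermediate
10 | 1-[2,6-dihydroxy-4-(methoxymethoxy)-3,5-bis(3-methylbut-2-enyl)phenyl]ethanone | CC(=O)c1c(O)c(CC=C(C)C)c(OCOC)c(CC=C(C)C)c1O | intermediate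
11 | 1-[2,4,6-tris(methoxymethoxy)-3,5-bis(3-methylbut-2-enyl)phenyl]ethanone | CC(=O)c1c(OCOC)c(CC=C(C)C)c(OCOC)c(CC=C(C)C)c1OCOC | intermediate
12 | 4-hydroxybenzaldehyde | O=Cc1ccc(O)cc1 | starting material
13 | 4-(methoxymethoxy)benzaldehyde | COCOc1ccc(C=O)cc1 | intermediate
14 | 3-hydroxy-3-[4-(methoxymethoxy)phenyl]-1-[2,4,6-tris(methoxymethoxy)-3,5-bis(3-methylbut-2-enyl)phenyl]propan-1-one (racemic) | COCOc1ccc(C(O)CC(=O)c2c(OCOC)c(CC=C(C)C)c(OCOC)c(CC=C(C)C)c2OCOC)cc1 | intermediate
15 | (E)-3-[4-(methoxymethoxy)phenyl]-1-[2,4,6-tris(methoxymethoxy)-3,5-bis(3-methylbut-2-enyl)phenyl]prop-2-en-1-one | COCOc1ccc(/C=C/C(=O)c2c(OCOC)c(CC=C(C)C)c(OCOC)c(CC=C(C)C)c2OCOC)cc1 | intermediate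
16 | [(2R,3S)-3-[4-(methoxymethoxy)phenyl]oxiran-2-yl][2,4,6-tris(methoxymethoxy)-3,5-bis(3-methylbut-2-enyl)phenyl]methanone | O=C(c1c(OCOC)c(CC=C(C)C)c(OCOC)c(CC=C(C)C)c1OCOC)[C@@H]1O[C@H]1c1ccc(OCOC)cc1 | intermediate
17 | [(2R,3S)-3-(4-hydroxyphenyl)oxiran-2-yl][2,4,6-trihydroxy-3,5-bis(3-methylbut-2-enyl)phenyl]methanone | O=C(c1c(O)c(CC=C(C)C)c(O)c(CC=C(C)C)c1O)[C@@H]1O[C@H]1c1ccc(O)cc1 | intermediate
18 | (2R,3R)-3,5,7-trihydroxy-2-(4-hydroxyphenyl)-6,8-bis(3-methylbut-2-enyl)-2,3-dihydrochromen-4-one (6,8-diprenylaromadendrin) | CC(C)=CCc1c(O)c(CC=C(C)C)c2c(c1O)C(=O)[C@H](O)[C@@H](c1ccc(O)cc1)O2 | target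

## Step count and least certain steps

Total step count: 9. Longest linear sequence: 7 steps (steps 1, 3, 4, 5, 7, 8 and 9, from 1 to 18). Steps 2 and 6 prepare the side components 4 and 13.

**Step 4 (key step).**
- What may go wrong: the tertiary allyl ethers may be lost by ionisation and elimination before or between the two shifts. A freshly formed ortho-prenylphenol may add across its own double bond on prolonged heating. A minor pathway through the acetyl-bearing carbon may transfer the allyl unit without net transposition.
- Fallback: the sigmatropic approach is abandoned. Starting from 1, both free ring carbons are C-prenylated directly with 1-bromo-3-methylbut-2-ene in cold aqueous KOH (ambident phenoxide alkylation, known for acylated 1,3,5-trihydroxybenzenes) to give 1-[2,4,6-trihydroxy-3,5-bis(3-methylbut-2-enyl)phenyl]ethanone F1. F1 is then tris-protected with NaH and chloromethyl methyl ether in DMF and rejoins the route at 11. This is short but unselective, since mono-, geminal di- and O-alkylation compete, which is why it is the second choice.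

**Step 3.**
- What may go wrong: the second etherification may stall, because the remaining hydroxyl of 5 is locked in a hydrogen bond to the acetyl group and crowded by it. The ethers may also be re-ionised by zerovalent palladium, with drift towards the linear prenyl ethers or C-allylation of the electron-rich ring.
- Fallback: the two prenyl groups are installed one at a time. Starting from 2, one equivalent of 4 under the same catalysis gives 5, which is isolated and heated as in step 4 to give 1-[2,6-dihydroxy-4-(methoxymethoxy)-3-(3-methylbut-2-enyl)phenyl]ethanone F2. F2 is etherified again with 4 at the less hindered hydroxyl (the one with no prenyl neighbour) to give 8, now isolated, and 8 is rearranged thermally to rejoin the route at 10. Each etherification then acts on a diphenol that still has one hydroxyl outside the chelate, at the cost of two extra steps.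

**Step 8.**
- What may go wrong: oxygen transfer may be slow or poorly face-selective, because the doubly ortho-substituted aryl ketone is twisted out of the enone plane and may fit the helical polypeptide badly.
- Fallback: catalyst control is replaced by resolution. Starting from 15, racemic Weitz–Scheffer epoxidation (H2O2, NaOH, MeOH/THF) should give 16 together with its enantiomer [(2S,3R)-3-[4-(methoxymethoxy)phenyl]oxiran-2-yl][2,4,6-tris(methoxymethoxy)-3,5-bis(3-methylbut-2-enyl)phenyl]methanone F3. The two are separated by preparative chromatography on a chiral stationary phase (cellulose tris(3,5-dimethylphenylcarbamate)), and the route is rejoined at 16.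

**Step 9.**
- What may go wrong: the alcohol solvent or chloride may open the epoxide before an ortho phenol is free, with erosion of the trans selectivity. On longer exposure, acid may promote addition of a liberated phenol across a neighbouring prenyl double bond.

## Further compounds

F1 | step 4 | 1-[2,4,6-trihydroxy-3,5-bis(3-methylbut-2-enyl)phenyl]ethanone | CC(=O)c1c(O)c(CC=C(C)C)c(O)c(CC=C(C)C)c1O
F2 | step 3 | 1-[2,6-dihydroxy-4-(methoxymethoxy)-3-(3-methylbut-2-enyl)phenyl]ethanone | CC(=O)c1c(O)c(CC=C(C)C)c(OCOC)cc1O
F3 | step 8 | [(2S,3R)-3-[4-(methoxymethoxy)phenyl]oxiran-2-yl][2,4,6-tris(methoxymethoxy)-3,5-bis(3-methylbut-2-enyl)phenyl]methanone | O=C(c1c(OCOC)c(CC=C(C)C)c(OCOC)c(CC=C(C)C)c1OCOC)[C@H]1O[C@@H]1c1ccc(OCOC)cc1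
A1 | alternative 1 | (2R,3S,4R)-5,7-bis(tert-butyldimethylsilyloxy)-2-[4-(tert-butyldimethylsilyloxy)phenyl]-4-methoxy-6,8-bis(3-methylbut-2-enyl)chroman-3-yl acetate (2,3-trans-3,4-trans) | CC(C)=CCc1c(O[Si](C)(C)C(C)(C)C)c(CC=C(C)C)c2c(c1O[Si](C)(C)C(C)(C)C)[C@@H](OC)[C@H](OC(C)=O)[C@@H](c1ccc(O[Si](C)(C)C(C)(C)C)cc1)O2
A2 | alternative 1 | 4,6-bis(tert-butyldimethylsilyloxy)-2-hydroxy-3,5-bis(3-methylbut-2-enyl)benzaldehyde | O=Cc1c(O)c(CC=C(C)C)c(O[Si](C)(C)C(C)(C)C)c(CC=C(C)C)c1O[Si](C)(C)C(C)(C)C
A3 | alternative 1 | 3,5-bis(tert-butyldimethylsilyloxy)-6-(methoxymethylidene)-2,4-bis(3-methylbut-2-enyl)cyclohexa-2,4-dien-1-one | COC=C1C(=O)C(CC=C(C)C)=C(O[Si](C)(C)C(C)(C)C)C(CC=C(C)C)=C1O[Si](C)(C)C(C)(C)C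
A4 | alternative 1 | (E)-2-[4-(tert-butyldimethylsilyloxy)phenyl]ethenyl acetate | CC(=O)O/C=C/c1ccc(O[Si](C)(C)C(C)(C)C)cc1
A5 | alternative 2 | 2,6-bis(3-methylbut-2-enyl)-3,5-bis(triisopropylsilyloxy)phenol | Oc1c(CC=C(C)C)c(O[Si](C(C)C)(C(C)C)C(C)C)cc(O[Si](C(C)C)(C(C)C)C(C)C)c1CC=C(C)C
A6 | alternative 2 | 4-(3-methylbut-2-enyl)-3-(triisopropylsilyloxy)cyclobut-2-en-1-one | O=C1C=C(O[Si](C(C)C)(C(C)C)C(C)C)C1CC=C(C)C
A7 | alternative 2 | triisopropyl[(5-methylhex-4-en-1-yn-1-yl)oxy]silane | CC(C)=CCC#CO[Si](C(C)C)(C(C)C)C(C)C
A8 | alternative 3 | (2R,3R)-5,7-dihydroxy-3-(methoxymethoxy)-2-[4-(methoxymethoxy)phenyl]-6,8-bis(3-methylbut-2-enyl)chroman-4-one | CC(C)=CCc1c(O)c(CC=C(C)C)c2c(c1O)C(=O)[C@H](OCOC)[C@@H](c1ccc(OCOC)cc1)O2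
A9 | alternative 3 | 1-methoxy-2,4-bis(3-methylbut-2-enyl)-1,3-bis(trimethylsilyloxy)buta-1,3-diene | COC(O[Si](C)(C)C)=C(CC=C(C)C)C(O[Si](C)(C)C)=CCC=C(C)C
A10 | alternative 3 | (2R,3R)-5-bromo-3-(methoxymethoxy)-2-[4-(methoxymethoxy)phenyl]-2,3-dihydropyran-4-one | BrC1=CO[C@H](c2ccc(OCOC)cc2)[C@@H](OCOC)C1=O
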